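**Target:** (3R,5S)-1-(4-hydroxy-3-methoxyphenyl)-7-(4-hydroxy-3,5-dimethoxyphenyl)heptane-3,5-diyl diacetate (12). Chain atoms are numbered C1 to C7 as in the target throughout; ring A is the 4-hydroxy-3-methoxyphenyl ring on C1, ring B the 4-hydroxy-3,5-dimethoxyphenyl ring on C7.

## Analysis of the target

The target is a linear 1,7-diarylheptane with secondary acetates at C3 and C5 and no ring other than the two arenes. The stereocentres C3 (R) and C5 (S) are syn across the C4 methylene; with two identical arenes the compound would be meso. The mirror plane through C4 is broken only by the methoxy group at C5 of ring B. The absolute configuration is therefore nothing more than the statement of which end of a syn-1,3-diacetate carries ring B, and the enantiomer is the same chain with rings A and B exchanged. The relative configuration is thus easy, while the absolute configuration is a problem of telling two almost identical chain ends apart. A catalyst with a purely local preference at each carbinol carbon gives the unwanted like (anti) pair, and any process that lets the two arenes exchange is a racemisation. Sensitive groups are the two free phenols (oxidation, competition in acylation), the two secondary acetates (labile to base and nucleophiles) and the electron-rich arenes. The second difficulty is placing acetyl groups on the two alcohols and not on the two phenols.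

## Retrosynthetic reasoning

**12 from 11.** The last disconnection removes two acetyl groups from the phenol oxygens: 12 comes from tetraacetate 11. Aryl acetates are far better acyl donors than secondary alkyl acetates, so the forward step only has to use this rate difference. This allows the phenols to be free during the acetylation and saves a separate protecting group operation.

**11 from 9 via 10.** The four acetyl groups and the silicon bridge are exchanged: 11 comes from tetraol 10, and 10 from the silylene-protected bis-phenol 9. No carbon–carbon bond is cut here; the step only trades the group that held O3 and O5 together for the acetates of the target.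

**9 from 8.** The C1–C2 single bond is traced back to an (E)-double bond and the two phenols to benzyl ethers, which gives 8. One hydrogenation saturates the alkene and frees both phenols while the allylic oxygen at C3 is still a poor leaving group (a silyl ether, not an acetate).

**8 from 4 and 6.** The C7–aryl bond is cut. Ring B comes from aryl bromide 6 and the chain from the terminal vinyl group (C6=C7) of 4, through alkylborane 7. This sp3–sp2 coupling is chosen over a second metathesis because it is irreversible and cannot exchange ring A for ring B at the other end, which in this target would mean loss of enantiomeric purity.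

**4 from 2 and 3 (key disconnection).** The C1=C2 double bond is cut and, at the same time, C2 and C6 are reconnected as a ring double bond. This leads to styrene 3 and the meso bicyclic alkene 2, in which C3 and C5 are the bridgeheads, C4 is the one-carbon bridge and O3–Si–O5 is the three-atom bridge. The forward reaction is an enantioselective ring-opening cross-metathesis: a chiral alkylidene catalyst must decide which of the two enantiotopic olefinic carbons of 2 receives the arylmethylidene of 3. That single decision attaches ring A, differentiates the chain ends at carbon and fixes the absolute configuration of C3 and C5 together. Their syn relation is already contained in the cis ring fusion. The precursor 2 is achiral, has thirteen carbons and is one step from a commercial diol.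

**2 from 1; 6 from 5.** Bicycle 2 comes from cis-cyclopent-4-ene-1,3-diol 1 by bridging the two oxygens with a di-tert-butylsilylene group. The bridge adds the strain and rigidity that ring opening needs and later serves as the diol protecting group. Bromide 6 comes from phenol 5 by O-benzylation.

## Alternatives that were turned down

**Alternative 1:** The textbook route cuts C4–C5 as an aldol bond. A chiral boron enolate of methyl ketone A1 (the benzyl ether of commercial zingerone) would add to aldehyde A2 to give β-hydroxy ketone A3, followed by chelation-controlled syn reduction (Narasaka–Prasad), acetylation and hydrogenolysis. It was turned down for these reasons: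
- The two stereocentres are set in two separate operations, the first with a stoichiometric chiral reagent.
- The acetate-type enolate of A1 has no α-substituent to organise the transition state, so its facial selectivity with an unbranched aldehyde is the weak point.
- A3 can dehydrate or undergo retro-aldol cleavage.
- A2 alone costs about three steps, so the route is no shorter, and it makes no use of the near-symmetry of the target.

**Alternative 2:** A two-directional route with an enzymatic key step. meso-Hepta-1,6-diene-3,5-diol A4 would be desymmetrised by a lipase to monoacetate A5, and the two vinyl groups would then be arylated one after the other by hydroboration and Suzuki–Miyaura coupling. It was turned down because the enzyme writes the information on oxygen while the target needs it on carbon. Both oxygens end up as acetates, and the two vinyl termini of A5 are equally reactive towards boranes or alkylidenes, since the OH/OAc difference lies three bonds from the reacting carbon. No reaction is available to pick one terminus, and protecting group exchanges would add steps without solving this. A4 itself would also need a diastereoselective synthesis of several steps.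

**Alternative 3:** A biomimetic route through β-diketone A6, reached in a few steps by condensation chemistry, followed by asymmetric double reduction with a ketoreductase or a chiral hydrogenation catalyst. It was turned down on stereochemical grounds. The C3 and C5 carbonyl groups differ only by the ring B methoxy group eight bonds away, so no catalyst can choose between them. A catalyst that reduces each carbonyl with the same local facial preference gives the anti diol. A syn-selective second reduction under substrate control would give the syn diol, but as an equal mixture of the target series and its enantiomer.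

Key step: step 2

**Assumption (one remark on the chemistry):** the sense in which the chiral ruthenium carbene selects between the enantiotopic olefinic carbons of 2 is drawn by analogy and has to be confirmed. The opposite sense would be met by the antipodal ligand or by exchanging the roles of the two aryl partners, since the enantiomer of the target differs only in which end carries ring B. Compounds 1, 3 and 5 are taken as catalogue compounds.

## Route

Step 1
Reactants: 1 cis-cyclopent-4-ene-1,3-diol (meso, 1R,3S)
Product: 2 (1R,5S)-3,3-di-tert-butyl-2,4-dioxa-3-silabicyclo[3.2.1]oct-6-ene (meso)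
Conditions: tBu2Si(OTf)2 (1.05 equiv, slow addition), 2,6-lutidine, CH2Cl2 (high dilution), 0 °C to rt
Reagents that add atoms: di-tert-butylsilyl bis(trifluoromethanesulfonate), CC(C)(C)[Si](OS(=O)(=O)C(F)(F)F)(OS(=O)(=O)C(F)(F)F)C(C)(C)C
Why: Silylene formation from a 1,3-diol and a dialkylsilyl bis-triflate; the cis diol can place both oxygens on one face of the envelope, the long Si–O bonds let the six-membered dioxasilinane span C1 and C3, and dilution favours the intramolecular second silylation; no stereocentre is created, the product is meso.

Step 2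
Reactants: 2 (1R,5S)-3,3-di-tert-butyl-2,4-dioxa-3-silabicyclo[3.2.1]oct-6-ene; 3 4-benzyloxy-3-methoxystyrene
Product: 4 (4S,6R)-4-[(E)-2-(4-benzyloxy-3-methoxyphenyl)ethenyl]-2,2-di-tert-butyl-6-ethenyl-1,3,2-dioxasilinane
Conditions: RuCl(=CH-C6H4-2-OiPr)(L*) 5 mol % (L* = C,O-chelating 1-(2'-oxido-1,1'-binaphthalen-2-yl)-3-mesityl-4,5-dihydroimidazol-2-ylidene, single atropisomer), NaI, 3 (3 equiv), THF, 22 °C
Reagents that add atoms: none
Why: Asymmetric ring-opening cross-metathesis: the chiral ruthenium benzylidene formed from the catalyst and 3 adds to the strained double bond of 2 from the exo face (the side of the CH2 bridge; the endo face is covered by the O–Si–O bridge), the ruthenacyclobutane opens with release of ring strain, and the new alkylidene is capped by a second molecule of 3 as a terminal vinyl group, which returns the benzylidene. The closest known reaction type is the ring-opening cross-metathesis of meso norbornenes and 8-oxabicyclo[3.2.1]oct-6-enes with styrenes by chiral ruthenium carbenes of this ligand class, which gives cis-2,6-dialkenyl tetrahydropyrans; 2 has the same bicyclo[3.2.1]oct-6-ene core with the heteroatoms moved into the three-atom bridge. No ring is closed: the cyclopentene is opened and the 1,3,2-dioxasilinane survives, so the syn relation of C3 and C5 is inherited from 1 and cannot be lost because neither C–O bond is touched. The absolute configuration of both stereocentres is set by catalyst control, namely by which enantiotopic olefinic carbon bonds to the benzylidene carbon inside the chiral pocket of the C,O-chelating carbene ligand. The step needs three selectivities: enantiotopic carbon selection, cross-metathesis over ring-opening polymerisation (secured by the excess of 3 and the moderate strain), and no second metathesis at the new vinyl group (secured by the branched allylic silyl ether next to it and the low cross-metathesis activity of chelated catalysts of this type). The alkene geometry is expected to be E and is in any case removed in step 5. One operation thus forms the C1=C2 bond, attaches ring A and differentiates the two chain ends.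

Step 3
Reactants: 5 4-bromo-2,6-dimethoxyphenol
Product: 6 2-(benzyloxy)-5-bromo-1,3-dimethoxybenzene
Conditions: BnBr, K2CO3, DMF, 60 °C
Reagents that add atoms: benzyl bromide, BrCc1ccccc1
Why: Williamson ether synthesis on a phenoxide; the two ortho methoxy groups slow but do not prevent O-alkylation with a reactive benzylic halide.

Step 4
Reactants: 4 (4S,6R)-4-[(E)-2-(4-benzyloxy-3-methoxyphenyl)ethenyl]-2,2-di-tert-butyl-6-ethenyl-1,3,2-dioxasilinane; 6 2-(benzyloxy)-5-bromo-1,3-dimethoxybenzene
Product: 8 (4S,6S)-4-[(E)-2-(4-benzyloxy-3-methoxyphenyl)ethenyl]-6-[2-(4-benzyloxy-3,5-dimethoxyphenyl)ethyl]-2,2-di-tert-butyl-1,3,2-dioxasilinane, via alkylborane 7 (not isolated)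
Conditions: 9-BBN-H (1.2 equiv), THF, 0 °C to rt; then 6, Pd(OAc)2 (5 mol %), SPhos (10 mol %), aq. K3PO4, THF, 60 °C
Reagents that add atoms: 9-borabicyclo[3.3.1]nonane, B1C2CCCC1CCC2 (its boron and carbons remain in 7 only; 8 keeps only the hydrogen at C6)
Why: Anti-Markovnikov hydroboration followed by B-alkyl Suzuki–Miyaura coupling; the bulky borane adds to the monosubstituted vinyl group much faster than to the 1,2-disubstituted styrenyl alkene, and the coupling forms the C7–aryl bond irreversibly, so ring A and ring B cannot exchange. The stereocentres are not involved (the descriptor at the ring B end changes only because the substituent priorities change).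

Step 5
Reactants: 8 (4S,6S)-4-[(E)-2-(4-benzyloxy-3-methoxyphenyl)ethenyl]-6-[2-(4-benzyloxy-3,5-dimethoxyphenyl)ethyl]-2,2-di-tert-butyl-1,3,2-dioxasilinane
Product: 9 (4R,6S)-2,2-di-tert-butyl-4-[2-(4-hydroxy-3-methoxyphenyl)ethyl]-6-[2-(4-hydroxy-3,5-dimethoxyphenyl)ethyl]-1,3,2-dioxasilinane
Conditions: H2 (1 atm), Pd/C (10 wt %), EtOAc/EtOH, rt
Reagents that add atoms: none
Why: Catalytic hydrogenation saturates the C1=C2 bond and hydrogenolysis cleaves both aryl benzyl ethers; the allylic oxygen at C3 is a silyl ether and a poor leaving group, so C–O hydrogenolysis should not compete with the fast saturation of the styrenyl alkene.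

Step 6
Reactants: 9 (4R,6S)-2,2-di-tert-butyl-4-[2-(4-hydroxy-3-methoxyphenyl)ethyl]-6-[2-(4-hydroxy-3,5-dimethoxyphenyl)ethyl]-1,3,2-dioxasilinane
Product: 11 (3R,5S)-1-(4-acetoxy-3-methoxyphenyl)-7-(4-acetoxy-3,5-dimethoxyphenyl)heptane-3,5-diyl diacetate, via tetraol 10 (not isolated)
Conditions: HF·pyridine, THF/pyridine, 0 °C to rt; then Ac2O (excess), DMAP, same flask, rt
Reagents that add atoms: acetic anhydride, CC(=O)OC(C)=O
Why: Fluoride-driven cleavage of the silylene (strong Si–F bonds) without touching C–O bonds, then exhaustive DMAP-catalysed acetylation of the crude polar tetraol; both stereocentres are carbinol carbons whose C–O bonds stay intact.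

Step 7
Reactants: 11 (3R,5S)-1-(4-acetoxy-3-methoxyphenyl)-7-(4-acetoxy-3,5-dimethoxyphenyl)heptane-3,5-diyl diacetate
Product: 12 (3R,5S)-1-(4-hydroxy-3-methoxyphenyl)-7-(4-hydroxy-3,5-dimethoxyphenyl)heptane-3,5-diyl diacetate
Conditions: pyrrolidine (2.5 equiv), CH2Cl2, 0 °C
Reagents that add atoms: none
Why: Chemoselective aminolysis of aryl acetates; a phenoxide is a far better leaving group than a secondary alkoxide, so a secondary amine at low temperature should remove only the two phenolic acetyl groups.

## Compound list

1 | cis-cyclopent-4-ene-1,3-diol (meso, 1R,3S) | O[C@H]1C=C[C@@H](O)C1 | starting material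
2 | (1R,5S)-3,3-di-tert-butyl-2,4-dioxa-3-silabicyclo[3.2.1]oct-6-ene (meso) | CC(C)(C)[Si]1(C(C)(C)C)O[C@H]2C=C[C@@H](O1)C2 | intermediate
3 | 4-benzyloxy-3-methoxystyrene | COc1cc(C=C)ccc1OCc1ccccc1 | starting material
4 | (4S,6R)-4-[(E)-2-(4-benzyloxy-3-methoxyphenyl)ethenyl]-2,2-di-tert-butyl-6-ethenyl-1,3,2-dioxasilinane | COc1cc(/C=C/[C@@H]2C[C@H](C=C)O[Si](C(C)(C)C)(C(C)(C)C)O2)ccc1OCc1ccccc1 | intermediate
5 | 4-bromo-2,6-dimethoxyphenol | COc1cc(Br)cc(OC)c1O | starting material
6 | 2-(benzyloxy)-5-bromo-1,3-dimethoxybenzene | COc1cc(Br)cc(OC)c1OCc1ccccc1 | intermediate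
7 | 9-[2-[(4S,6S)-6-[(E)-2-(4-benzyloxy-3-methoxyphenyl)ethenyl]-2,2-di-tert-butyl-1,3,2-dioxasilinan-4-yl]ethyl]-9-borabicyclo[3.3.1]nonane (not isolated) | COc1cc(/C=C/[C@@H]2C[C@H](CCB3C4CCCC3CCC4)O[Si](C(C)(C)C)(C(C)(C)C)O2)ccc1OCc1ccccc1 | intermediate
8 | (4S,6S)-4-[(E)-2-(4-benzyloxy-3-methoxyphenyl)ethenyl]-6-[2-(4-benzyloxy-3,5-dimethoxyphenyl)ethyl]-2,2-di-tert-butyl-1,3,2-dioxasilinane | COc1cc(/C=C/[C@@H]2C[C@H](CCc3cc(OC)c(OCc4ccccc4)c(OC)c3)O[Si](C(C)(C)C)(C(C)(C)C)O2)ccc1OCc1ccccc1 | intermediate
9 | (4R,6S)-2,2-di-tert-butyl-4-[2-(4-hydroxy-3-methoxyphenyl)ethyl]-6-[2-(4-hydroxy-3,5-dimethoxyphenyl)ethyl]-1,3,2-dioxasilinane | COc1cc(CC[C@@H]2C[C@H](CCc3cc(OC)c(O)c(OC)c3)O[Si](C(C)(C)C)(C(C)(C)C)O2)ccc1O | intermediate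
10 | (3R,5S)-1-(4-hydroxy-3-methoxyphenyl)-7-(4-hydroxy-3,5-dimethoxyphenyl)heptane-3,5-diol (not isolated) | COc1cc(CC[C@H](C[C@H](CCc2cc(OC)c(O)c(OC)c2)O)O)ccc1O | intermediate
11 | (3R,5S)-1-(4-acetoxy-3-methoxyphenyl)-7-(4-acetoxy-3,5-dimethoxyphenyl)heptane-3,5-diyl diacetate | COc1cc(CC[C@H](C[C@H](CCc2cc(OC)c(OC(C)=O)c(OC)c2)OC(C)=O)OC(C)=O)ccc1OC(C)=O | intermediate
12 | (3R,5S)-1-(4-hydroxy-3-methoxyphenyl)-7-(4-hydroxy-3,5-dimethoxyphenyl)heptane-3,5-diyl diacetate | COc1cc(CC[C@H](C[C@H](CCc2cc(OC)c(O)c(OC)c2)OC(C)=O)OC(C)=O)ccc1O | target

## Step count and risk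

Total step count: 7. Longest linear sequence: 6 (steps 1, 2, 4, 5, 6, 7); step 3 is the side branch.

**Step 2 (key step).**
- What may go wrong: insufficient discrimination between the two enantiotopic olefinic carbons, which here is the same as partial exchange of the chain ends; also ring-opening polymerisation of 2 or a second metathesis at the new vinyl group.
- Why: the substrate is new, and its O–Si–O bridge lies farther from the alkene than the oxygen bridge of the precedent, so the chiral pocket may read it less well.
- Fallback: a stepwise chain construction that sets out from 6 and 3 and comes back at 8. A Heck reaction of 6 with allyl alcohol (Pd(OAc)2, Bu4NCl, NaHCO3, DMF) would give 3-(4-benzyloxy-3,5-dimethoxyphenyl)propanal F1 (the same compound as A2). Cross-metathesis of 3 with methyl vinyl ketone (second-generation Hoveyda–Grubbs catalyst RuCl2(=CH-C6H4-2-OiPr)(H2IMes)) would give (E)-4-(4-benzyloxy-3-methoxyphenyl)but-3-en-2-one F2. The diisopinocampheylboron enolate of F2 (Ipc2BCl of the appropriate antipode, Et3N) would add to F1 to give (S,E)-1-(4-benzyloxy-3-methoxyphenyl)-7-(4-benzyloxy-3,5-dimethoxyphenyl)-5-hydroxyhept-1-en-3-one F3. Chelation-controlled reduction (Et2BOMe, NaBH4) would give (3S,5S,E)-1-(4-benzyloxy-3-methoxyphenyl)-7-(4-benzyloxy-3,5-dimethoxyphenyl)hept-1-ene-3,5-diol F4, and tBu2Si(OTf)2 with 2,6-lutidine would convert F4 into 8.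

**Step 1.**
- What may go wrong: intermolecular silylation to oligomeric silyl ethers instead of closure of the bridged ring.
- Why: the bicyclo[3.2.1] bridge demands the diaxial conformer of the diol.
- Fallback: from 1, bridging with boron in place of silicon, coming back at 4. Condensation of 1 with phenylboronic acid (toluene, water removal) would give (1R,5S)-3-phenyl-2,4-dioxa-3-borabicyclo[3.2.1]oct-6-ene F5, whose planar boron eases the bridge. Ring-opening cross-metathesis with 3 as in step 2 would give (4S,6R)-4-[(E)-2-(4-benzyloxy-3-methoxyphenyl)ethenyl]-6-ethenyl-2-phenyl-1,3,2-dioxaborinane F6. Exchange with pinacol would free (3S,5R,E)-1-(4-benzyloxy-3-methoxyphenyl)hepta-1,6-diene-3,5-diol F7, and silylene formation on this open-chain syn diol, which is unstrained, would give 4. The boron bridge is not carried further because the liberated phenylboronic acid would compete in step 4.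

**Step 4.**
- What may go wrong: slow oxidative addition of the electron-rich bromide, so that protodeboronation or β-hydride elimination of the alkyl intermediate takes over; partial hydroboration of the styrenyl alkene.
- Fallback: a second metathesis in place of the coupling, from 4 and 6, coming back at 9. Vinylation of 6 (potassium vinyltrifluoroborate, PdCl2(dppf), K2CO3, THF/H2O) would give 4-benzyloxy-3,5-dimethoxystyrene F8. Cross-metathesis of 4 with F8 (second-generation Hoveyda–Grubbs catalyst RuCl2(=CH-C6H4-2-OiPr)(H2IMes), short reaction time to avoid exchange at the existing styrenyl bond) would give (4S,6R)-4-[(E)-2-(4-benzyloxy-3-methoxyphenyl)ethenyl]-6-[(E)-2-(4-benzyloxy-3,5-dimethoxyphenyl)ethenyl]-2,2-di-tert-butyl-1,3,2-dioxasilinane F9. Hydrogenation of F9 under the conditions of step 5 gives 9.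

**Step 7.**
- What may go wrong: incomplete differentiation of aryl and alkyl acetates, with loss or migration of a secondary acetyl group.
- Why: the ring B acetate is flanked by two methoxy groups and reacts more slowly than the ring A acetate, which narrows the window.
- Fallback: orthogonal protection instead of a rate difference, from 8, coming back at 12. Diimide reduction of 8 (2-nitrobenzenesulfonyl hydrazide, Et3N) would saturate the alkene and keep the benzyl ethers, giving (4R,6S)-4-[2-(4-benzyloxy-3-methoxyphenyl)ethyl]-6-[2-(4-benzyloxy-3,5-dimethoxyphenyl)ethyl]-2,2-di-tert-butyl-1,3,2-dioxasilinane F10. HF·pyridine would give (3R,5S)-1-(4-benzyloxy-3-methoxyphenyl)-7-(4-benzyloxy-3,5-dimethoxyphenyl)heptane-3,5-diol F11. Ac2O with DMAP would give (3R,5S)-1-(4-benzyloxy-3-methoxyphenyl)-7-(4-benzyloxy-3,5-dimethoxyphenyl)heptane-3,5-diyl diacetate F12, and hydrogenolysis (H2, Pd/C, EtOAc) of F12 would give 12.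

## Further compounds

F1 | step 2 | 3-(4-benzyloxy-3,5-dimethoxyphenyl)propanal | COc1cc(CCC=O)cc(OC)c1OCc1ccccc1
F2 | step 2 | (E)-4-(4-benzyloxy-3-methoxyphenyl)but-3-en-2-one | COc1cc(/C=C/C(C)=O)ccc1OCc1ccccc1
F3 | step 2 | (S,E)-1-(4-benzyloxy-3-methoxyphenyl)-7-(4-benzyloxy-3,5-dimethoxyphenyl)-5-hydroxyhept-1-en-3-one | COc1cc(/C=C/C(=O)C[C@@H](O)CCc2cc(OC)c(OCc3ccccc3)c(OC)c2)ccc1OCc1ccccc1
F4 | step 2 | (3S,5S,E)-1-(4-benzyloxy-3-methoxyphenyl)-7-(4-benzyloxy-3,5-dimethoxyphenyl)hept-1-ene-3,5-diol | COc1cc(/C=C/[C@@H](O)C[C@@H](O)CCc2cc(OC)c(OCc3ccccc3)c(OC)c2)ccc1OCc1ccccc1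
F5 | step 1 | (1R,5S)-3-phenyl-2,4-dioxa-3-borabicyclo[3.2.1]oct-6-ene (meso) | c1ccccc1B1O[C@H]2C=C[C@@H](O1)C2
F6 | step 1 | (4S,6R)-4-[(E)-2-(4-benzyloxy-3-methoxyphenyl)ethenyl]-6-ethenyl-2-phenyl-1,3,2-dioxaborinane | COc1cc(/C=C/[C@@H]2C[C@H](C=C)OB(c3ccccc3)O2)ccc1OCc1ccccc1
F7 | step 1 | (3S,5R,E)-1-(4-benzyloxy-3-methoxyphenyl)hepta-1,6-diene-3,5-diol | COc1cc(/C=C/[C@@H](O)C[C@H](C=C)O)ccc1OCc1ccccc1
F8 | step 4 | 4-benzyloxy-3,5-dimethoxystyrene | COc1cc(C=C)cc(OC)c1OCc1ccccc1
F9 | step 4 | (4S,6R)-4-[(E)-2-(4-benzyloxy-3-methoxyphenyl)ethenyl]-6-[(E)-2-(4-benzyloxy-3,5-dimethoxyphenyl)ethenyl]-2,2-di-tert-butyl-1,3,2-dioxasilinane | COc1cc(/C=C/[C@@H]2C[C@H](/C=C/c3cc(OC)c(OCc4ccccc4)c(OC)c3)O[Si](C(C)(C)C)(C(C)(C)C)O2)ccc1OCc1ccccc1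
F10 | step 7 | (4R,6S)-4-[2-(4-benzyloxy-3-methoxyphenyl)ethyl]-6-[2-(4-benzyloxy-3,5-dimethoxyphenyl)ethyl]-2,2-di-tert-butyl-1,3,2-dioxasilinane | COc1cc(CC[C@@H]2C[C@H](CCc3cc(OC)c(OCc4ccccc4)c(OC)c3)O[Si](C(C)(C)C)(C(C)(C)C)O2)ccc1OCc1ccccc1
F11 | step 7 | (3R,5S)-1-(4-benzyloxy-3-methoxyphenyl)-7-(4-benzyloxy-3,5-dimethoxyphenyl)heptane-3,5-diol | COc1cc(CC[C@@H](O)C[C@@H](O)CCc2cc(OC)c(OCc3ccccc3)c(OC)c2)ccc1OCc1ccccc1
F12 | step 7 | (3R,5S)-1-(4-benzyloxy-3-methoxyphenyl)-7-(4-benzyloxy-3,5-dimethoxyphenyl)heptane-3,5-diyl diacetate | COc1cc(CC[C@H](C[C@H](CCc2cc(OC)c(OCc3ccccc3)c(OC)c2)OC(C)=O)OC(C)=O)ccc1OCc1ccccc1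
A1 | alternative 1 | 4-(4-benzyloxy-3-methoxyphenyl)butan-2-one | COc1cc(CCC(C)=O)ccc1OCc1ccccc1
A2 | alternative 1 | 3-(4-benzyloxy-3,5-dimethoxyphenyl)propanal | COc1cc(CCC=O)cc(OC)c1OCc1ccccc1
A3 | alternative 1 | (S)-1-(4-benzyloxy-3-methoxyphenyl)-7-(4-benzyloxy-3,5-dimethoxyphenyl)-5-hydroxyheptan-3-one | COc1cc(CCC(=O)C[C@H](CCc2cc(OC)c(OCc3ccccc3)c(OC)c2)O)ccc1OCc1ccccc1
A4 | alternative 2 | (3R,5S)-hepta-1,6-diene-3,5-diol (meso) | C=C[C@H](O)C[C@H](O)C=C
A5 | alternative 2 | (3R,5S)-5-hydroxyhepta-1,6-dien-3-yl acetate | C=C[C@H](OC(C)=O)C[C@H](O)C=C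
A6 | alternative 3 | 1-(4-hydroxy-3-methoxyphenyl)-7-(4-hydroxy-3,5-dimethoxyphenyl)heptane-3,5-dione | COc1cc(CCC(=O)CC(=O)CCc2cc(OC)c(O)c(OC)c2)ccc1O
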